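**Retrosynthetic overview**
- Target flavanone ⇐ its 7-O-MOM ether ⇐ 7-(methoxymethoxy)-6,8-diprenylchromone + (2,2-dimethyl-2H-chromen-6-yl)boronic acid; the C2–C1′ bond and the only stereocentre (2S) come from a rhodium-catalysed enantioselective 1,4-addition.
- The diprenylchromone ⇐ 6,8-diiodo-7-(methoxymethoxy)chromone (twofold Stille prenylation) ⇐ 7-hydroxychromone; ring A and pyranone ring C are bought.
- The boronic acid ⇐ 6-bromo-2,2-dimethyl-2H-chromene ⇐ 2-(4-bromo-2-ethenylphenyl)propan-2-yl hydroperoxide, by a one-pot aryl carbon-to-oxygen shift (Criegee–Hock) and oxonia-6π ring closure that makes O1–C8a and C2–C3 of the dimethylpyran ring; the hydroperoxide ⇐ tertiary alcohol ⇐ methyl 4-bromo-2-ethenylbenzoate ⇐ methyl 4-bromo-2-iodobenzoate.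
- Enabling feature: in the 2,2-dimethyl-2H-pyran ring, C2 carries O1 and both methyl groups (an acetone-level carbon, a latent oxocarbenium ArO–C(+)Me2), and C3=C4 is a styrene double bond ortho to O1 on the benzene ring. A 2-arylpropan-2-yl hydroperoxide with an ortho-vinyl group is therefore the same ring with O1 not yet inserted between C2 and C8a.
- Ring order: benzene rings and ring C are given; the dimethylpyran ring is closed in step 4; the fragments are joined in step 9.

Key step: step 4

Remark: the dimethylpyran ring is numbered as in 2H-chromene (O1, C2, C3, C4, C4a, C8a) and the rest as in flavanone; the target SMILES corresponds to the 2S configuration.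

**Route**

Step 1
Reactants: 1 methyl 4-bromo-2-iodobenzoate
Product: 2 methyl 4-bromo-2-ethenylbenzoate
Conditions: vinylboronic acid pinacol ester (1.05 equiv), Pd(PPh3)4 (3 mol %), K2CO3 (2 equiv), 1,4-dioxane/H2O (4:1), 60 °C
Reagents that add atoms: vinylboronic acid pinacol ester, C=CB1OC(C)(C)C(C)(C)O1
Why: Suzuki–Miyaura coupling in which oxidative addition of zerovalent palladium is far faster at the C–I than at the C–Br bond, so that with one equivalent of boronate only the iodide should be vinylated and the bromide is kept for step 5.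

Step 2
Reactants: 2 methyl 4-bromo-2-ethenylbenzoate
Product: 4 2-(4-bromo-2-ethenylphenyl)propan-2-ol, via aryl methyl ketone 3 (not isolated)
Conditions: MeMgBr (3 equiv), THF, 0 °C → rt; aq. NH4Cl
Reagents that add atoms: methylmagnesium bromide, C[Mg]Br
Why: Double Grignard addition to the ester (through the methyl ketone) should give the tertiary benzylic alcohol, the aryl bromide and the styrene being inert to MeMgBr at this temperature.

Step 3
Reactants: 4 2-(4-bromo-2-ethenylphenyl)propan-2-ol
Product: 5 2-(4-bromo-2-ethenylphenyl)propan-2-yl hydroperoxide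
Conditions: 50 % aq. H2O2 (10 equiv), H2SO4 (0.1 equiv), Et2O, 0 °C → rt; washed free of H2O2 and dried, not distilled
Reagents that add atoms: hydrogen peroxide, OO
Why: Acid-catalysed perhydrolysis of a tertiary benzylic alcohol (ionisation to the cumyl cation, which is captured by the large excess of the alpha-effect nucleophile H2O2) should give the tertiary hydroperoxide, while cold dilute acid is too weak to start O–O cleavage or to protonate the styrene.

Step 4
Reactants: 5 2-(4-bromo-2-ethenylphenyl)propan-2-yl hydroperoxide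
Product: 8 6-bromo-2,2-dimethyl-2H-chromene, via peroxy trifluoroacetate 6 (not isolated), via trifluoroacetoxy ketal 7 (not isolated)
Conditions: (CF3CO)2O (1.2 equiv), 4 Å MS, CH2Cl2, −40 °C → 0 °C; then aq. NaHCO3
Reagents that add atoms: none
Why: Proposed new method: O-trifluoroacetylation of 5 gives perester 6, whose O–O bond ionises with a concerted 1,2-shift of the aryl carbon (the future C8a) from carbon to oxygen (Criegee–Hock rearrangement), which makes the O1–C8a bond and an aryloxy(dimethyl)oxocarbenium ion that is stored reversibly as its trifluoroacetate adduct 7. The 2-oxoniahexatriene C2=O1(+)–C8a=C4a–C4=C3 of this ion then closes by a thermal disrotatory oxonia-6π electrocyclisation (equally a 6-endo Prins-type attack of the vinyl CH2 on the oxocarbenium carbon) to make the C2–C3 bond and the pyran ring, and the O1-stabilised chroman-4-yl cation so formed loses the C3 proton to give the C3=C4 double bond. The closest known reaction types are the Hock cleavage of cumyl hydroperoxides and the Criegee rearrangement of tertiary peresters, the capture of Hock-type oxocarbenium ions by carbon π-nucleophiles, the ring closure of imines of 2-vinylanilines to dihydroquinolines, and the acid-catalysed dehydration of chroman-4-ols to 2H-chromenes, which passes through the same cation. No stereocentre is formed. The step needs aryl and not methyl migration, secured by the much higher migratory aptitude of an aryl group that carries a conjugating ortho-vinyl substituent and only a weakly deactivating para-bromine, and it needs ring closure to win over hydrolysis to phenol and acetone, secured by the water-free anhydride activation, the ortho placement of the vinyl group that holds C3 within bonding distance of C2, and the fact that 7 and the isopropenyl ether both return to the same oxocarbenium ion under the trifluoroacetic acid that is set free.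

Step 5
Reactants: 8 6-bromo-2,2-dimethyl-2H-chromene
Product: 11 (2,2-dimethyl-2H-chromen-6-yl)boronic acid, via aryllithium 9 (not isolated), via lithium aryltriisopropoxyborate 10 (not isolated)
Conditions: n-BuLi (1.1 equiv), THF, −78 °C; B(OiPr)3 (1.5 equiv), −78 °C → rt; 1 M aq. HCl to pH 5
Reagents that add atoms: triisopropyl borate, CC(C)OB(OC(C)C)OC(C)C; water, O
Why: Bromine–lithium exchange at −78 °C followed by borylation with B(OiPr)3 and mild acidic hydrolysis is the standard route to arylboronic acids, and the chromene double bond and ether are inert to n-BuLi at this temperature.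

Step 6
Reactants: 12 7-hydroxy-4H-chromen-4-one
Product: 14 7-hydroxy-6,8-diiodo-4H-chromen-4-one, via 8-iodo phenol 13 (not isolated)
Conditions: N-iodosuccinimide (2.2 equiv), CF3CO2H (0.1 equiv), MeCN/DMF, 0 °C → rt
Reagents that add atoms: N-iodosuccinimide, O=C1CCC(=O)N1I
Why: Electrophilic aromatic iodination; C8 and C6 are each ortho to the C7 hydroxyl and ortho or para to the ring oxygen O1, so both should be iodinated well before the electron-poor pyranone position C3 reacts.

Step 7
Reactants: 14 7-hydroxy-6,8-diiodo-4H-chromen-4-one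
Product: 15 6,8-diiodo-7-(methoxymethoxy)-4H-chromen-4-one
Conditions: MOMCl (1.5 equiv), i-Pr2NEt (2 equiv), CH2Cl2, 0 °C → rt
Reagents that add atoms: chloromethyl methyl ether, COCCl
Why: O-Alkylation (Williamson type) of the acidic, doubly ortho-substituted phenol with the small electrophile MOMCl; the acetal masks the phenol, which as its phenoxide would deactivate the chromone in steps 8 and 9.

Step 8
Reactants: 15 6,8-diiodo-7-(methoxymethoxy)-4H-chromen-4-one
Product: 17 7-(methoxymethoxy)-6,8-bis(3-methylbut-2-en-1-yl)-4H-chromen-4-one, via mono-prenyl iodide 16 (not isolated)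
Conditions: Bu3SnCH2CH=CMe2 (2.6 equiv), Pd(PPh3)4 (10 mol %), DMF, 90 °C
Reagents that add atoms: tributyl(3-methylbut-2-en-1-yl)stannane, CCCC[Sn](CCCC)(CCCC)CC=C(C)C
Why: Twofold Stille coupling; oxidative addition at both C–I bonds, transmetalation of the allylic stannane and reductive elimination at the less substituted allyl terminus should give the linear prenyl groups under neutral conditions that leave the base-sensitive chromone and the MOM acetal intact.

Step 9
Reactants: 17 7-(methoxymethoxy)-6,8-bis(3-methylbut-2-en-1-yl)-4H-chromen-4-one; 11 (2,2-dimethyl-2H-chromen-6-yl)boronic acid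
Product: 18 (2S)-2-(2,2-dimethyl-2H-chromen-6-yl)-7-(methoxymethoxy)-6,8-bis(3-methylbut-2-en-1-yl)-2,3-dihydro-4H-chromen-4-one
Conditions: 11 (2 equiv), [Rh(OH)(cod)]2 (3 mol %), (S)-2,2′-bis[bis(3,4,5-trifluorophenyl)phosphino]-6,6′-dimethoxy-1,1′-biphenyl (6.6 mol %), toluene/H2O (10:1), 40 °C
Reagents that add atoms: none
Why: Hayashi–Miyaura reaction (rhodium-catalysed enantioselective 1,4-addition of an arylboronic acid to a chromone): the aryl–rhodium species formed by transmetalation adds to C2 across one enantiotopic face of the C2=C3 bond, selected by the electron-poor atropisomeric bisphosphine (the (S)-ligand is expected, by analogy with the face selectivity of this ligand family on cyclic enones, to give 2S, and a trial on chromone itself would fix the antipode before material is committed), and protonation of the oxa-π-allyl rhodium by water releases the flavanone.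

Step 10
Reactants: 18 (2S)-2-(2,2-dimethyl-2H-chromen-6-yl)-7-(methoxymethoxy)-6,8-bis(3-methylbut-2-en-1-yl)-2,3-dihydro-4H-chromen-4-one
Product: 19 (2S)-2-(2,2-dimethyl-2H-chromen-6-yl)-7-hydroxy-6,8-bis(3-methylbut-2-en-1-yl)-2,3-dihydro-4H-chromen-4-one (the target flavanone)
Conditions: 3 M HCl in MeOH, rt → 40 °C
Reagents that add atoms: none
Why: Acid-catalysed acetal cleavage (transacetalisation to dimethoxymethane) of the hindered aryl MOM ether, whose phenol is a good leaving group para to the ketone, should proceed under conditions mild enough that the prenyl groups do not cyclise onto the freed phenol, the chromene is not hydrated and C2 keeps its configuration.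

**Compound list**
1 | methyl 4-bromo-2-iodobenzoate | COC(=O)c1ccc(Br)cc1I | starting material
2 | methyl 4-bromo-2-ethenylbenzoate | COC(=O)c1ccc(Br)cc1C=C | intermediate
3 | 1-(4-bromo-2-ethenylphenyl)ethan-1-one (not isolated) | CC(=O)c1ccc(Br)cc1C=C | intermediate
4 | 2-(4-bromo-2-ethenylphenyl)propan-2-ol | CC(C)(O)c1ccc(Br)cc1C=C | intermediate
5 | 2-(4-bromo-2-ethenylphenyl)propan-2-yl hydroperoxide | CC(C)(OO)c1ccc(Br)cc1C=C | intermediate
6 | 2-(4-bromo-2-ethenylphenyl)propan-2-yl trifluoroperoxyacetate (not isolated) | CC(C)(OOC(=O)C(F)(F)F)c1ccc(Br)cc1C=C | intermediate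
7 | 2-(4-bromo-2-ethenylphenoxy)propan-2-yl trifluoroacetate (not isolated) | CC(C)(OC(=O)C(F)(F)F)Oc1ccc(Br)cc1C=C | intermediate
8 | 6-bromo-2,2-dimethyl-2H-chromene | CC1(C)C=Cc2cc(Br)ccc2O1 | intermediate
9 | (2,2-dimethyl-2H-chromen-6-yl)lithium (not isolated) | [Li]c1ccc2OC(C)(C)C=Cc2c1 | intermediate
10 | lithium (2,2-dimethyl-2H-chromen-6-yl)tri(propan-2-yloxy)borate (not isolated) | [Li+].CC(C)O[B-](OC(C)C)(OC(C)C)c1ccc2OC(C)(C)C=Cc2c1 | intermediate
11 | (2,2-dimethyl-2H-chromen-6-yl)boronic acid | CC1(C)C=Cc2cc(B(O)O)ccc2O1 | intermediate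
12 | 7-hydroxy-4H-chromen-4-one | O=c1ccoc2cc(O)ccc12 | starting material
13 | 7-hydroxy-8-iodo-4H-chromen-4-one (not isolated; the C8 position is expected to react first) | O=c1ccoc2c(I)c(O)ccc12 | intermediate
14 | 7-hydroxy-6,8-diiodo-4H-chromen-4-one | O=c1ccoc2c(I)c(O)c(I)cc12 | intermediate
15 | 6,8-diiodo-7-(methoxymethoxy)-4H-chromen-4-one | COCOc1c(I)cc2c(=O)ccoc2c1I | intermediate
16 | 8-iodo-7-(methoxymethoxy)-6-(3-methylbut-2-en-1-yl)-4H-chromen-4-one (not isolated; the less hindered C6 iodide is expected to couple first) | COCOc1c(CC=C(C)C)cc2c(=O)ccoc2c1I | intermediate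
17 | 7-(methoxymethoxy)-6,8-bis(3-methylbut-2-en-1-yl)-4H-chromen-4-one | COCOc1c(CC=C(C)C)cc2c(=O)ccoc2c1CC=C(C)C | intermediate
18 | (2S)-2-(2,2-dimethyl-2H-chromen-6-yl)-7-(methoxymethoxy)-6,8-bis(3-methylbut-2-en-1-yl)-2,3-dihydro-4H-chromen-4-one | CC(C)=CCc1cc2c(c(CC=C(C)C)c1OCOC)O[C@H](c1ccc3c(c1)C=CC(C)(C)O3)CC2=O | intermediate
19 | (2S)-2-(2,2-dimethyl-2H-chromen-6-yl)-7-hydroxy-6,8-bis(3-methylbut-2-en-1-yl)-2,3-dihydro-4H-chromen-4-one (the target flavanone) | CC(C)=CCc1cc2c(c(CC=C(C)C)c1O)O[C@H](c1ccc3c(c1)C=CC(C)(C)O3)CC2=O | target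

**Step count**
Total: 10 steps. Longest linear sequence: 7 steps (steps 1, 2, 3, 4, 5, 9, 10).

**Steps most likely to fail**

Step 4 (Proposed new method). The oxocarbenium ion may be diverted before the ring closes. Possible diversions are hydrolysis by adventitious water to phenol and acetone, proton loss to an isopropenyl ether that is not re-protonated, attack of the vinyl group on the peroxide oxygen, and acid-induced oligomerisation of the styrene or of the product. The fallback uses known chemistry, sets out from 5 and comes back at 8. Compound 5 is cleaved in the ordinary Hock manner (H2SO4 cat., acetone, rt) to 4-bromo-2-ethenylphenol F1. This is O-alkylated with 3-chloro-3-methylbut-1-yne (CuCl2·2H2O cat., DBU, MeCN, 0 °C) to 4-bromo-2-ethenyl-1-[(2-methylbut-3-yn-2-yl)oxy]benzene F2. Semi-hydrogenation of the alkyne (H2, Pd/CaCO3 poisoned with Pb(OAc)2, quinoline, EtOAc) should give 4-bromo-2-ethenyl-1-[(2-methylbut-3-en-2-yl)oxy]benzene F3. Ring-closing metathesis of the two vinyl groups (second-generation Grubbs catalyst RuCl2(=CHPh)(PCy3)(H2IMes), CH2Cl2, 40 °C) should then close C3=C4 and deliver 8.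

Step 9. Carborhodation of the electron-rich, 8-substituted chromone may be slow, so that protodeboronation of 11 takes over. The enantiomeric purity may also erode through ring opening and reclosure of the product (retro-oxa-Michael). The fallback sets out from 8 and 17 and comes back at 18. Compound 8 is lithiated and formylated (n-BuLi, THF, −78 °C; DMF; dilute aq. HCl) to 2,2-dimethyl-2H-chromene-6-carbaldehyde F4. Compound 17 is opened with hydroxide (2 M aq. NaOH, EtOH, 70 °C), which removes C2 as formate and should give 1-[2-hydroxy-4-(methoxymethoxy)-3,5-bis(3-methylbut-2-en-1-yl)phenyl]ethan-1-one F5. Claisen–Schmidt condensation of F5 with F4 (KOH, EtOH, rt) should give (E)-3-(2,2-dimethyl-2H-chromen-6-yl)-1-[2-hydroxy-4-(methoxymethoxy)-3,5-bis(3-methylbut-2-en-1-yl)phenyl]prop-2-en-1-one F6. Enantioselective intramolecular oxa-Michael addition of F6 with a quinine- or quinidine-derived bifunctional thiourea (pseudo-enantiomer chosen for 2S, toluene, rt) should give 18. Lower selectivity is expected on this path, so the enantiomeric purity would be raised by crystallisation if needed.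

Step 8. Allylic transposition during transmetalation and reductive elimination may give 1,1-dimethylallyl instead of prenyl groups. The reaction may also stall after the first coupling at the hindered C8 iodide, or lose iodine by protodeiodination. The fallback builds the prenyl groups by aromatic Claisen rearrangement; it sets out from 12 and comes back at 17. Compound 12 is O-alkylated with 3-chloro-3-methylbut-1-yne (CuCl2·2H2O cat., DBU, MeCN, 0 °C) to 7-[(2-methylbut-3-yn-2-yl)oxy]-4H-chromen-4-one F7. Semi-hydrogenation (H2, Pd/CaCO3 poisoned with Pb(OAc)2, quinoline, EtOAc) should give 7-[(2-methylbut-3-en-2-yl)oxy]-4H-chromen-4-one F8. Heating (N,N-diethylaniline, 130 °C) should give 7-hydroxy-8-(3-methylbut-2-en-1-yl)-4H-chromen-4-one F9 by [3,3] shift; any 6-prenyl isomer converges in the second round. The same three operations are then repeated, through 8-(3-methylbut-2-en-1-yl)-7-[(2-methylbut-3-yn-2-yl)oxy]-4H-chromen-4-one F10 and 8-(3-methylbut-2-en-1-yl)-7-[(2-methylbut-3-en-2-yl)oxy]-4H-chromen-4-one F11, to 7-hydroxy-6,8-bis(3-methylbut-2-en-1-yl)-4H-chromen-4-one F12. MOM protection of F12 (MOMCl, i-Pr2NEt, CH2Cl2) gives 17.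

Further compounds
F1 | step 4 | 4-bromo-2-ethenylphenol | Oc1ccc(Br)cc1C=C
F2 | step 4 | 4-bromo-2-ethenyl-1-[(2-methylbut-3-yn-2-yl)oxy]benzene | C#CC(C)(C)Oc1ccc(Br)cc1C=C
F3 | step 4 | 4-bromo-2-ethenyl-1-[(2-methylbut-3-en-2-yl)oxy]benzene | C=CC(C)(C)Oc1ccc(Br)cc1C=C
F4 | step 9 | 2,2-dimethyl-2H-chromene-6-carbaldehyde | CC1(C)C=Cc2cc(C=O)ccc2O1
F5 | step 9 | 1-[2-hydroxy-4-(methoxymethoxy)-3,5-bis(3-methylbut-2-en-1-yl)phenyl]ethan-1-one | CC(=O)c1cc(CC=C(C)C)c(OCOC)c(CC=C(C)C)c1O
F6 | step 9 | (E)-3-(2,2-dimethyl-2H-chromen-6-yl)-1-[2-hydroxy-4-(methoxymethoxy)-3,5-bis(3-methylbut-2-en-1-yl)phenyl]prop-2-en-1-one | COCOc1c(CC=C(C)C)cc(C(=O)/C=C/c2ccc3OC(C)(C)C=Cc3c2)c(O)c1CC=C(C)C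
F7 | step 8 | 7-[(2-methylbut-3-yn-2-yl)oxy]-4H-chromen-4-one | C#CC(C)(C)Oc1ccc2c(=O)ccoc2c1
F8 | step 8 | 7-[(2-methylbut-3-en-2-yl)oxy]-4H-chromen-4-one | C=CC(C)(C)Oc1ccc2c(=O)ccoc2c1
F9 | step 8 | 7-hydroxy-8-(3-methylbut-2-en-1-yl)-4H-chromen-4-one | CC(C)=CCc1c(O)ccc2c(=O)ccoc12
F10 | step 8 | 8-(3-methylbut-2-en-1-yl)-7-[(2-methylbut-3-yn-2-yl)oxy]-4H-chromen-4-one | C#CC(C)(C)Oc1ccc2c(=O)ccoc2c1CC=C(C)C
F11 | step 8 | 8-(3-methylbut-2-en-1-yl)-7-[(2-methylbut-3-en-2-yl)oxy]-4H-chromen-4-one | C=CC(C)(C)Oc1ccc2c(=O)ccoc2c1CC=C(C)C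
F12 | step 8 | 7-hydroxy-6,8-bis(3-methylbut-2-en-1-yl)-4H-chromen-4-one | CC(C)=CCc1cc2c(=O)ccoc2c(CC=C(C)C)c1O
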